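**Retrosynthetic overview**
1. C10–C11 is made last: copper-catalysed enantioselective SN2' coupling of the (E)-alkenylalane from ring alkyne 16 with allylic phosphate 23 sets the quaternary C10 and its vinyl group.
2. The only ring is closed in step 8, before the fragments are joined. The C16–C21 bond forms by cation–olefin cyclisation of Me2C(+)–CH(Me)–, the cation that C-methylation of the terminal isopropylidene gives in the alga. Here it is made in one flask from an ester by double methyl addition and ionisation; an (E)-allylsilane ends the cyclisation as the exocyclic methylene with C16/C20 trans.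
3. Cyclisation substrate 13 comes from 1,1-dichloroalkene 6 by two Negishi couplings (Me3SiCH2ZnCl, then alkylzinc 12). C13 comes from (S)-citronellal, C20 from Ru–BINAP hydrogenation of tulipalin A.
4. Phosphate 23 comes from farnesyl acetate by SeO2 oxidation and copper-catalysed asymmetric SN2' methylation (sets C3, a chemical copy of the second C-methylation).

Locants: chain C1–C15 as in the systematic name of 25; ring carbons C16 (CH carrying the chain), C17 (C=CH2), C18, C19, C20 (CHMe), C21 (CMe2).

Assumption: the target is taken exactly as the SMILES is written, i.e. (3R,10S,13S) in the chain and (16S,20S) with the ring substituents trans; for the three enantioselective catalysts (steps 5, 11, 13) the ligand enantiomer named is assumed to give the stated configuration, and its antipode is used if a test run shows the opposite sense.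

**Route**

Step 1
Reactants: 1 (S)-citronellal [(3S)-3,7-dimethyloct-6-enal]
Product: 3 (3S)-3,7-dimethyloct-6-en-1-yne, via alkenyl nonaflate 2 (not isolated)
Conditions: C4F9SO2F (1.3 equiv), P2-Et phosphazene base (2.5 equiv), DMF, −20 → 23 °C
Reagents that add atoms: none
Why: The enolisable aldehyde is O-sulfonylated and the alkenyl nonaflate loses nonaflate by base-induced β-elimination (carbonyl-to-alkyne conversion through an alkenyl sulfonate), while the β-stereocentre (C13 of the target) is not acidic and stays untouched.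

Step 2
Reactants: 3 (3S)-3,7-dimethyloct-6-en-1-yne
Product: 5 (4S)-4-methylhex-5-ynal, via ozonide 4 (not isolated)
Conditions: O3, CH2Cl2, −78 °C (Sudan red end point); then Me2S, −78 → 23 °C
Reagents that add atoms: ozone, [O-][O+]=O
Why: Ozonolysis with reductive work-up cleaves the electron-rich trisubstituted alkene far faster than the terminal alkyne, which exposes C16 as the aldehyde.

Step 3
Reactants: 5 (4S)-4-methylhex-5-ynal
Product: 6 (5S)-1,1-dichloro-5-methylhept-1-en-6-yne
Conditions: BrCCl3 (1.5 equiv), PPh3 (3 equiv), MeCN, 0 → 23 °C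
Reagents that add atoms: bromotrichloromethane, ClC(Cl)(Cl)Br
Why: Wittig-type gem-dichloro-olefination (Ramirez/Corey–Fuchs first stage) with Ph3P=CCl2 formed in the flask adds C17 as a dihalide ready for two selective couplings.

Step 4
Reactants: 6 (5S)-1,1-dichloro-5-methylhept-1-en-6-yne
Product: 7 [(2Z,6S)-2-chloro-6-methyloct-2-en-7-yn-1-yl]trimethylsilane
Conditions: Me3SiCH2MgCl (1.3 equiv), ZnCl2 (1.4 equiv), THF, 0 °C; then 6, PdCl2(DPEphos) (3 mol %), THF–DMF, 23 → 50 °C
Reagents that add atoms: (trimethylsilyl)methylmagnesium chloride, C[Si](C)(C)C[Mg]Cl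
Why: Trans-selective Negishi mono-coupling of a 1,1-dichloroalkene, in which palladium inserts into the C–Cl bond trans to the alkyl chain and the zinc reagent (no β-hydrogen; the slight excess of ZnCl2 leaves no basic Grignard for the alkyne) puts CH2SiMe3 trans to C15.

Step 5
Reactants: 8 α-methylene-γ-butyrolactone (tulipalin A)
Product: 9 (3S)-3-methyloxolan-2-one
Conditions: H2 (60 atm), Ru(OAc)2[(R)-BINAP] (0.5 mol %), CH2Cl2, 50 °C
Reagents that add atoms: none
Why: Ru–BINAP asymmetric hydrogenation of the exocyclic α-methylene lactone, with the carbonyl oxygen binding ruthenium so that hydrogen is delivered to one enantioface, sets the methyl-bearing centre that becomes C20 (S).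

Step 6
Reactants: 9 (3S)-3-methyloxolan-2-one
Product: 11 ethyl (2S)-4-bromo-2-methylbutanoate, via bromo acid 10 (not isolated)
Conditions: HBr (gas), EtOH, 0 → 23 °C
Reagents that add atoms: hydrogen bromide, Br; ethanol, CCO
Why: Acid-mediated SN2 opening of the lactone at the CH2–O carbon by bromide followed by Fischer esterification, conditions under which the α-stereocentre is not enolised.

Step 7
Reactants: 11 ethyl (2S)-4-bromo-2-methylbutanoate; 7 [(2Z,6S)-2-chloro-6-methyloct-2-en-7-yn-1-yl]trimethylsilane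
Product: 13 ethyl (2S,5E,9S)-2,9-dimethyl-5-[(trimethylsilyl)methyl]undec-5-en-10-ynoate, via alkylzinc bromide 12 (not isolated)
Conditions: 11, Zn dust (2 equiv), LiCl (1.5 equiv), THF, 50 °C; then 7, Pd(PtBu3)2 (4 mol %), THF–NMP, 60 °C
Reagents that add atoms: none
Why: LiCl-promoted zinc insertion followed by Negishi alkyl–alkenyl coupling, which with the bulky trialkylphosphine catalyst retains the alkene geometry and therefore places C18 cis to C15 (the (E)-allylsilane).

Step 8
Reactants: 13 ethyl (2S,5E,9S)-2,9-dimethyl-5-[(trimethylsilyl)methyl]undec-5-en-10-ynoate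
Product: 16 (3S)-3-methyl-5-[(1S,3S)-2,2,3-trimethyl-6-methylidenecyclohexyl]pent-1-yne, via magnesium alkoxide 14 (not isolated), via titanium alkoxide 15 (not isolated)
Conditions: MeMgBr (3 M in Et2O, 2.2 equiv), CH2Cl2, −20 → 0 °C; then 2,6-di-tert-butyl-4-methylpyridine (0.5 equiv), TiCl4 (4 equiv), −78 → −40 °C
Reagents that add atoms: methylmagnesium bromide, C[Mg]Br
Why: Proposed new method: double Grignard addition turns the ester into a tertiary alkoxide which, once on titanium, ionises without releasing acid (closest known chemistry: TiCl4-mediated ionisation of tertiary carbinols and chlorides with capture by allylsilanes, and allylsilane-terminated cation–olefin cyclisation) to the gem-dimethyl cation, and the (E)-allylsilane captures it through a chair in which the alkene geometry forces the C16 chain axial and the C20 methyl stays equatorial to avoid a 1,3-diaxial clash, so C16 is set trans to C20 (16S) and loss of silicon leaves the double bond exocyclic.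

Step 9
Reactants: 17 (2E,6E)-farnesyl acetate
Product: 18 (2E,6E,10E)-12-hydroxy-3,7,11-trimethyldodeca-2,6,10-trien-1-yl acetate
Conditions: SeO2 (0.3 equiv), t-BuOOH (3 equiv), salicylic acid (0.1 equiv), CH2Cl2, 23 °C
Reagents that add atoms: tert-butyl hydroperoxide, CC(C)(C)OO
Why: Selenium dioxide allylic oxidation (ene reaction then 2,3-shift) attacks the (E)-methyl of the most electron-rich, terminal trisubstituted alkene, the alkene next to the acetate being deactivated.

Step 10
Reactants: 18 (2E,6E,10E)-12-hydroxy-3,7,11-trimethyldodeca-2,6,10-trien-1-yl acetate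
Product: 20 (2E,6E,10E)-12-chloro-3,7,11-trimethyldodeca-2,6,10-trien-1-yl acetate, via mesylate 19 (not isolated)
Conditions: MsCl (1.3 equiv), 2,4,6-collidine (2 equiv), LiCl (3 equiv), DMF, 0 °C
Reagents that add atoms: lithium chloride, [Li+].[Cl-]
Why: Mesylation and direct SN2 displacement by chloride at the primary allylic carbon give the allylic chloride without allylic transposition or loss of alkene geometry.

Step 11
Reactants: 20 (2E,6E,10E)-12-chloro-3,7,11-trimethyldodeca-2,6,10-trien-1-yl acetate
Product: 22 (2E,6E,10R)-3,7,10,11-tetramethyldodeca-2,6,11-trien-1-ol, via acetate 21 (not isolated)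
Conditions: MeMgBr (1.3 equiv, slow addition), Cu(O2CC4H3S) (copper thiophene-2-carboxylate, 3 mol %), (S,S,S)-binaphthol-derived phosphoramidite of bis[1-(2-methoxyphenyl)ethyl]amine (3.3 mol %), CH2Cl2, −78 °C; then MeOH, K2CO3, 23 °C
Reagents that add atoms: methylmagnesium bromide, C[Mg]Br
Why: Copper-catalysed asymmetric SN2' allylic alkylation of a 2-methyl-substituted allylic chloride delivers methyl to the γ-carbon under ligand control, setting the (R)-centre (C3 of the target) and creating the isopropenyl group, after which the acetate is removed by methanolysis.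

Step 12
Reactants: 22 (2E,6E,10R)-3,7,10,11-tetramethyldodeca-2,6,11-trien-1-ol
Product: 23 diethyl (2E,6E,10R)-3,7,10,11-tetramethyldodeca-2,6,11-trien-1-yl phosphate
Conditions: ClP(O)(OEt)2 (1.3 equiv), Et3N (2 equiv), DMAP (0.1 equiv), CH2Cl2, 0 → 23 °C
Reagents that add atoms: diethyl chlorophosphate, CCOP(=O)(Cl)OCC
Why: O-phosphorylation of the primary allylic alcohol gives the leaving group needed for copper-catalysed SN2' substitution.

Step 13
Reactants: 16 (3S)-3-methyl-5-[(1S,3S)-2,2,3-trimethyl-6-methylidenecyclohexyl]pent-1-yne; 23 diethyl (2E,6E,10R)-3,7,10,11-tetramethyldodeca-2,6,11-trien-1-yl phosphate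
Product: 25 (3R,6E,10S,11E,13S)-10-ethenyl-2,3,6,10,13-pentamethyl-15-[(1S,3S)-2,2,3-trimethyl-6-methylidenecyclohexyl]pentadeca-1,6,11-triene, via alkenylalane 24 (not isolated)
Conditions: 16 (1.5 equiv), i-Bu2AlH (1.5 equiv), hexanes, 55 °C; then 23 (1.0 equiv), CuCl2·2H2O (3 mol %), Ag2(L)2 (1.5 mol %; L = (4S,5S)-1-(2,6-diethylphenyl)-4,5-diphenyl-3-(2-sulfonatophenyl)imidazolin-2-ylidene), THF, −15 °C
Reagents that add atoms: none
Why: Syn hydroalumination gives the (E)-alkenylalane, and NHC–copper-catalysed enantioselective SN2' allylic substitution transfers the alkenyl group to the methyl-bearing alkene carbon of the (E)-allylic phosphate, forming the quaternary C10 (S, catalyst-controlled) and its vinyl group.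

**Compound list**
1 | (S)-citronellal, (3S)-3,7-dimethyloct-6-enal | O=CC[C@@H](C)CCC=C(C)C | starting material
2 | (3S)-3,7-dimethylocta-1,6-dien-1-yl nonafluorobutane-1-sulfonate (E/Z mixture) | CC(C)=CCC[C@H](C)C=COS(=O)(=O)C(F)(F)C(F)(F)C(F)(F)C(F)(F)F | intermediate
3 | (3S)-3,7-dimethyloct-6-en-1-yne | C#C[C@@H](C)CCC=C(C)C | intermediate
4 | 3,3-dimethyl-5-[(3S)-3-methylpent-4-yn-1-yl]-1,2,4-trioxolane | C#C[C@@H](C)CCC1OOC(C)(C)O1 | intermediate
5 | (4S)-4-methylhex-5-ynal | C#C[C@@H](C)CCC=O | intermediate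
6 | (5S)-1,1-dichloro-5-methylhept-1-en-6-yne | C#C[C@@H](C)CCC=C(Cl)Cl | intermediate
7 | [(2Z,6S)-2-chloro-6-methyloct-2-en-7-yn-1-yl]trimethylsilane | C#C[C@@H](C)CC/C=C(Cl)/C[Si](C)(C)C | intermediate
8 | α-methylene-γ-butyrolactone (tulipalin A) | C=C1CCOC1=O | starting material
9 | (3S)-3-methyloxolan-2-one | C[C@H]1CCOC1=O | intermediate
10 | (2S)-4-bromo-2-methylbutanoic acid | BrCC[C@H](C)C(=O)O | intermediate
11 | ethyl (2S)-4-bromo-2-methylbutanoate | BrCC[C@H](C)C(=O)OCC | intermediate
12 | [(3S)-4-ethoxy-3-methyl-4-oxobutyl]zinc bromide | Br[Zn]CC[C@H](C)C(=O)OCC | intermediate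
13 | ethyl (2S,5E,9S)-2,9-dimethyl-5-[(trimethylsilyl)methyl]undec-5-en-10-ynoate | C#C[C@@H](C)CC/C=C(\CC[C@H](C)C(=O)OCC)C[Si](C)(C)C | intermediate
14 | bromomagnesium (3S,6E,10S)-2,3,10-trimethyl-6-[(trimethylsilyl)methyl]dodec-6-en-11-yn-2-olate | C#C[C@@H](C)CC/C=C(\CC[C@H](C)C(C)(C)O[Mg]Br)C[Si](C)(C)C | intermediate
15 | trichlorotitanium (3S,6E,10S)-2,3,10-trimethyl-6-[(trimethylsilyl)methyl]dodec-6-en-11-yn-2-olate | C#C[C@@H](C)CC/C=C(\CC[C@H](C)C(C)(C)O[Ti](Cl)(Cl)Cl)C[Si](C)(C)C | intermediate
16 | (3S)-3-methyl-5-[(1S,3S)-2,2,3-trimethyl-6-methylidenecyclohexyl]pent-1-yne | C#C[C@@H](C)CC[C@H]1C(=C)CC[C@H](C)C1(C)C | intermediate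
17 | (2E,6E)-farnesyl acetate | CC(C)=CCC/C(C)=C/CC/C(C)=C/COC(C)=O | starting material
18 | (2E,6E,10E)-12-hydroxy-3,7,11-trimethyldodeca-2,6,10-trien-1-yl acetate | OC/C(C)=C/CC/C(C)=C/CC/C(C)=C/COC(C)=O | intermediate
19 | (2E,6E,10E)-12-(methanesulfonyloxy)-3,7,11-trimethyldodeca-2,6,10-trien-1-yl acetate | CS(=O)(=O)OC/C(C)=C/CC/C(C)=C/CC/C(C)=C/COC(C)=O | intermediate
20 | (2E,6E,10E)-12-chloro-3,7,11-trimethyldodeca-2,6,10-trien-1-yl acetate | ClC/C(C)=C/CC/C(C)=C/CC/C(C)=C/COC(C)=O | intermediate
21 | (2E,6E,10R)-3,7,10,11-tetramethyldodeca-2,6,11-trien-1-yl acetate | C=C(C)[C@H](C)CC/C(C)=C/CC/C(C)=C/COC(C)=O | intermediate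
22 | (2E,6E,10R)-3,7,10,11-tetramethyldodeca-2,6,11-trien-1-ol | C=C(C)[C@H](C)CC/C(C)=C/CC/C(C)=C/CO | intermediate
23 | diethyl (2E,6E,10R)-3,7,10,11-tetramethyldodeca-2,6,11-trien-1-yl phosphate | C=C(C)[C@H](C)CC/C(C)=C/CC/C(C)=C/COP(=O)(OCC)OCC | intermediate
24 | diisobutyl{(1E,3S)-3-methyl-5-[(1S,3S)-2,2,3-trimethyl-6-methylidenecyclohexyl]pent-1-en-1-yl}alane | CC(C)C[Al](CC(C)C)/C=C/[C@@H](C)CC[C@H]1C(=C)CC[C@H](C)C1(C)C | intermediate
25 | (3R,6E,10S,11E,13S)-10-ethenyl-2,3,6,10,13-pentamethyl-15-[(1S,3S)-2,2,3-trimethyl-6-methylidenecyclohexyl]pentadeca-1,6,11-triene | C=C[C@@](C)(/C=C/[C@@H](C)CC[C@H]1C(=C)CC[C@H](C)C1(C)C)CC/C=C(\C)CC[C@@H](C)C(=C)C | target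

**Step count and risks**
Total: 13 steps. Longest linear sequence: 7 steps (1, 2, 3, 4, 7, 8, 13, from (S)-citronellal).

Most likely to fail:

Step 8 (cyclisation). The free tertiary cation may suffer hydride shift from C20 (loss of the C20 configuration, five-membered by-products) or elimination. The fallback avoids a free cation. It sets out from 13, which is converted (MeNHOMe·HCl, i-PrMgCl, THF) into the Weinreb amide F1, then (MeMgBr) into the methyl ketone F2, and then (Ph3P=CH2, THF, −78 → 0 °C) into the isopropenyl compound F3. Hydrogen-atom transfer from a cobalt hydride to the isopropenyl group [Co(C36H52N2O2) salen complex, N-fluoro-2,4,6-trimethylpyridinium tetrafluoroborate, (Me2SiH)2O, hexafluoroisopropanol, 0 °C] generates the same tertiary centre as an alkylcobalt species, which the allylsilane displaces in the same chair. This comes back to the route at 16.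

Step 11 (asymmetric SN2' methylation). Methyl Grignard reagents can give lower SN2'/SN2 ratios and ee on aliphatic 2-methylallyl chlorides. The fallback takes the stereocentre from a Sharpless epoxidation. It sets out from 18: Ti(OiPr)4, L-(+)-diethyl tartrate and t-BuOOH (CH2Cl2, −20 °C) give the epoxy alcohol F4. AlMe3 (hexane–CH2Cl2, −20 → 0 °C) opens it at C10 with inversion to the diol F5. Thiocarbonyldiimidazole gives the cyclic thionocarbonate F6. P(OMe)3 at 110 °C (Corey–Winter) then releases the isopropenyl group. This comes back to the route at 21, which is methanolysed to 22 as in step 11.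

Step 13 (fragment union). The γ-branched alkenylalane may transfer slowly or with reduced SN2' selectivity or er. The fallback changes the nucleophile to a boronate activated by alkoxide. It sets out from 16: pinacolborane with Cp2Zr(H)Cl (10 mol %) and Et3N at 60 °C gives the (E)-alkenylboronate F7. F7 is coupled with 23 using CuCl, the imidazolinium salt of the same chiral sulfonate carbene and NaOMe in THF at 22 °C. This comes back to the route at 25.

**Further compounds**
F1 | step 8 | (2S,5E,9S)-N-methoxy-N,2,9-trimethyl-5-[(trimethylsilyl)methyl]undec-5-en-10-ynamide | C#C[C@@H](C)CC/C=C(\CC[C@H](C)C(=O)N(C)OC)C[Si](C)(C)C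
F2 | step 8 | (3S,6E,10S)-3,10-dimethyl-6-[(trimethylsilyl)methyl]dodec-6-en-11-yn-2-one | C#C[C@@H](C)CC/C=C(\CC[C@H](C)C(C)=O)C[Si](C)(C)C
F3 | step 8 | {(2E,6S)-2-[(3S)-3,4-dimethylpent-4-en-1-yl]-6-methyloct-2-en-7-yn-1-yl}trimethylsilane | C#C[C@@H](C)CC/C=C(\CC[C@H](C)C(C)=C)C[Si](C)(C)C
F4 | step 11 | (2E,6E)-9-[(2S,3S)-3-(hydroxymethyl)-3-methyloxiran-2-yl]-3,7-dimethylnona-2,6-dien-1-yl acetate | OC[C@]1(C)O[C@H]1CC/C(C)=C/CC/C(C)=C/COC(C)=O
F5 | step 11 | (2E,6E,10R,11R)-11,12-dihydroxy-3,7,10,11-tetramethyldodeca-2,6-dien-1-yl acetate | OC[C@](C)(O)[C@H](C)CC/C(C)=C/CC/C(C)=C/COC(C)=O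
F6 | step 11 | (2E,6E,10R)-3,7-dimethyl-10-[(4R)-4-methyl-2-sulfanylidene-1,3-dioxolan-4-yl]undeca-2,6-dien-1-yl acetate | S=C1OC[C@](C)(O1)[C@H](C)CC/C(C)=C/CC/C(C)=C/COC(C)=O
F7 | step 13 | 4,4,5,5-tetramethyl-2-{(1E,3S)-3-methyl-5-[(1S,3S)-2,2,3-trimethyl-6-methylidenecyclohexyl]pent-1-en-1-yl}-1,3,2-dioxaborolane | CC1(C)OB(OC1(C)C)/C=C/[C@@H](C)CC[C@H]2C(=C)CC[C@H](C)C2(C)C
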